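**Retrosynthetic overview**
1. The five-membered ring of the benzo-bicyclo[3.2.1]octene is formed last. A retro-Michael cut at C8a–aryl gives a benzoquinone hanging from C5 of a cis-fused tetrahydronaphthalene-1,4-dione, and that quinone comes from a 2,5-dimethoxyphenyl group.
2. The cyclohexene ring is cut by retro-Diels–Alder into an (E)-dehydroprenyl arene (diene) and the prenyl-bearing C2=C3 bond of prenylbenzoquinone (dienophile), combined in the uncatalysed endo/"ortho" mode.
3. The free quinone would react at C5=C6, and Lewis acids would reverse the orientation. A catalytic asymmetric Diels–Alder reaction with sacrificial cyclopentadiene therefore masks C5=C6 first, and its stereocentres steer the key cycloaddition before leaving as cyclopentadiene.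
4. Ring order: norbornene mask on, then the cyclohexene ring (sets C4a and C5), then mask off, then the five-membered ring (sets C8a).
5. Starting materials: 1,4-dimethoxybenzene, prenyl bromide, cyclopentadiene, 2,5-dimethoxybenzaldehyde and diethyl methallylphosphonate.

Locants from compound 13 onward follow 4a,5,8,8a-tetrahydronaphthalene-1,4-dione numbering: C4a carries the prenyl group, C5 the aryl group, C7 the methyl group.
The enantiomer of the prolinol-derived catalyst is chosen so that 7 is formed with the configuration drawn; both catalyst enantiomers are equally available.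

**Step 1**
Reactants: 1 1,4-dimethoxybenzene; 2 prenyl bromide (1-bromo-3-methylbut-2-ene)
Product: 4 1,4-dimethoxy-2-(3-methylbut-2-en-1-yl)benzene, via (2,5-dimethoxyphenyl)lithium 3 (not isolated)
Conditions: n-BuLi, TMEDA, THF, 0 °C; CuI (10 mol%), then 2, −78 °C to rt
Reagents that add atoms: none
Why: Directed ortho-lithiation followed by copper-assisted SN2 allylation gives the linear prenyl arene, and no stereocentre is formed.

**Step 2**
Reactants: 4 1,4-dimethoxy-2-(3-methylbut-2-en-1-yl)benzene
Product: 5 2-(3-methylbut-2-en-1-yl)-1,4-benzoquinone (prenylbenzoquinone)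
Conditions: CAN (2.2 equiv), MeCN–H2O 3:1, 0 °C, 20 min
Reagents that add atoms: water, O
Why: Oxidative demethylation of a 1,4-dimethoxyarene to the p-quinone is fast at 0 °C and leaves the trisubstituted alkene untouched, and no stereocentre is formed.

**Step 3**
Reactants: 5 prenylbenzoquinone; 6 cyclopenta-1,3-diene (freshly cracked from commercial dicyclopentadiene)
Product: 7 (1S,4R,4aS,8aR)-6-(3-methylbut-2-en-1-yl)-1,4,4a,8a-tetrahydro-1,4-methanonaphthalene-5,8-dione (endo adduct)
Conditions: o-tolyl-oxazaborolidine·Tf2NH (20 mol%, the enantiomer that delivers 7), CH2Cl2, −78 °C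
Reagents that add atoms: none
Why: In this catalytic enantioselective Diels–Alder reaction cyclopentadiene adds endo and only to the more reactive unsubstituted C5=C6 bond, while the cationic oxazaborolidine, bound to the more basic carbonyl remote from the prenyl group, shields one face and sets the four relay stereocentres.

**Step 4**
Reactants: 8 2,5-dimethoxybenzaldehyde; 9 diethyl (2-methylprop-2-en-1-yl)phosphonate
Product: 11 1,4-dimethoxy-2-[(1E)-3-methylbuta-1,3-dien-1-yl]benzene, via lithiated phosphonate 10 (not isolated)
Conditions: 9, n-BuLi, THF–DMPU, −78 °C; then 8, −78 °C to rt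
Reagents that add atoms: none
Why: Horner–Wadsworth–Emmons olefination of an aromatic aldehyde with the α-lithiated allylic phosphonate gives the (E)-1-aryl diene, and no stereocentre is formed.

**Step 5**
Reactants: 7 norbornene-masked prenylquinone; 11 (E)-dehydroprenyl dimethoxybenzene
Product: 13 (4aS,5R,8aR)-5-(2,5-dimethoxyphenyl)-7-methyl-4a-(3-methylbut-2-en-1-yl)-4a,5,8,8a-tetrahydronaphthalene-1,4-dione (cis-fused; aryl cis to both carbonyl carbons, trans to prenyl), via norbornene-masked bis-adduct 12 (not isolated)
Conditions: 7 (1.2 equiv), BHT, CH2Cl2, 13 kbar, 25 °C, 72 h, dark; evaporate; o-dichlorobenzene, 180 °C, N2 sparge, 1 h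
Reagents that add atoms: none
Why: In this high-pressure Diels–Alder reaction followed by a retro-Diels–Alder reaction only the prenyl-bearing alkene of 7 is free, the two unhindered termini (diene CH2 and enedione CH) bond first so the aryl-bearing carbon joins the prenyl-bearing carbon (uncatalysed "ortho" mode), the diene approaches endo from the convex face syn to H-4a/H-8a of 7 and so sets C4a (S), C5 (R) and the provisional C8a (R), and at 180 °C the strained norbornene loses cyclopentadiene while the cyclohexene ring stays.

**Step 6**
Reactants: 13 Diels–Alder adduct (dimethyl ether)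
Product: 15 target CNP0166383.1, (4aS,5R,8aR)-5,8a-(3,6-dihydroxy-1,2-phenylene)-7-methyl-4a-(3-methylbut-2-en-1-yl)-4a,5,8,8a-tetrahydronaphthalene-1,4-dione, via quinone 14 (not isolated)
Conditions: CAN (2.1 equiv), MeCN–H2O 3:1, 0 °C, 15 min; extraction; TFA (10 mol%), CH2Cl2, rt, Ar
Reagents that add atoms: water, O
Why: After oxidative demethylation to the quinone, a biomimetic acid-catalysed intramolecular Michael addition closes the ring, because C8a is the only enolisable position and its enol can reach the quinone CH next to the attachment point only on the face where the quinone hangs from C5, so the C8a–aryl bond forms cis to the C5–aryl bond (C8a becomes R, the old ring fusion is inverted) and tautomerisation to the hydroquinone makes the step irreversible.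

**Compound list**
1 | 1,4-dimethoxybenzene | COc1ccc(OC)cc1 | starting material
2 | prenyl bromide | CC(C)=CCBr | starting material
3 | (2,5-dimethoxyphenyl)lithium | COc1ccc(OC)c([Li])c1 | intermediate
4 | 1,4-dimethoxy-2-(3-methylbut-2-en-1-yl)benzene | COc1ccc(OC)c(CC=C(C)C)c1 | intermediate
5 | 2-(3-methylbut-2-en-1-yl)-1,4-benzoquinone | CC(C)=CCC1=CC(=O)C=CC1=O | intermediate
6 | cyclopenta-1,3-diene | C1C=CC=C1 | starting material
7 | (1S,4R,4aS,8aR)-6-prenyl-1,4,4a,8a-tetrahydro-1,4-methanonaphthalene-5,8-dione (endo) | CC(C)=CCC1=CC(=O)[C@@H]2[C@@H]3C=C[C@@H](C3)[C@@H]2C1=O | intermediate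
8 | 2,5-dimethoxybenzaldehyde | COc1ccc(OC)c(C=O)c1 | starting material
9 | diethyl (2-methylprop-2-en-1-yl)phosphonate | CCOP(=O)(CC(C)=C)OCC | starting material
10 | α-lithiated 9 | CCOP(=O)(OCC)C([Li])C(C)=C | intermediate
11 | 1,4-dimethoxy-2-[(1E)-3-methylbuta-1,3-dien-1-yl]benzene | COc1ccc(OC)c(/C=C/C(C)=C)c1 | intermediate
12 | 13 carrying cyclopentadiene endo across C2–C3, with the norbornene on the face of the dione ring that bears prenyl and H-8a (cis-anti-cis) | CC(C)=CC[C@@]12C(=O)[C@H]3[C@H]4C=C[C@H](C4)[C@H]3C(=O)[C@@H]1CC(C)=C[C@@H]2c1cc(OC)ccc1OC | intermediate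
13 | (4aS,5R,8aR)-5-(2,5-dimethoxyphenyl)-7-methyl-4a-prenyl-4a,5,8,8a-tetrahydronaphthalene-1,4-dione | CC(C)=CC[C@@]12C(=O)C=CC(=O)[C@@H]1CC(C)=C[C@@H]2c1cc(OC)ccc1OC | intermediate
14 | (4aS,5R,8aR)-5-(3,6-dioxocyclohexa-1,4-dien-1-yl)-7-methyl-4a-prenyl-4a,5,8,8a-tetrahydronaphthalene-1,4-dione | CC(C)=CC[C@@]12C(=O)C=CC(=O)[C@@H]1CC(C)=C[C@@H]2C1=CC(=O)C=CC1=O | intermediate
15 | CNP0166383.1 (4aS,5R,8aR); on the one-carbon bridge C4a, the C4 carbonyl lies over the benzo bridge and the prenyl group over the C6=C7 bridge | CC(C)=CC[C@@]12C(=O)C=CC(=O)[C@@]13CC(C)=C[C@@H]2c1c(O)ccc(O)c13 | target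

**Total steps:** 6. **Longest linear sequence:** 5 (steps 1, 2, 3, 5, 6).

**Three steps most likely to fail**

**Step 5.** The dienophile is a trisubstituted enedione. Its prenyl group must fold toward the norbornene alkene as a quaternary centre forms next to a benzylic one. Conversion or endo/"ortho" selectivity may therefore be poor, and heating instead of pressure would leak free quinone by premature retro-Diels–Alder.

The fallback sets out from 5 and comes back at 13, and it replaces the bulky mask with a small, electron-withdrawing oxirane. Asymmetric phase-transfer nucleophilic epoxidation of 5 (t-BuOOH, N-(9-anthracenylmethyl)cinchonidinium or -cinchoninium bromide (whichever leads to the 1S,6R epoxide), aq. KOH, toluene, 0 °C) attacks only the unsubstituted C5=C6 bond and gives epoxyquinone F1. This dienophile is more reactive, has nothing over its other face and cannot revert, so it can simply be heated with 11 (toluene, 70 °C). The diene adds anti to the oxirane oxygen, endo and "ortho", to give oxirane-masked adduct F2. Reductive deoxygenation of the α,β-epoxy diketone (NaI, NaOAc, AcOH, acetone, rt) restores the C2=C3 alkene and delivers 13.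

**Step 6.** The ring closure is formally 5-endo-trig. Quinone 14 can also tautomerise through H-5 to an o-quinone methide. In addition, the free enedione alkene is exposed to both oxidant and acid.

The fallback sets out from 12 (isolated after the pressure stage) and comes back at 15, with unmasking and ring closure exchanged. CAN converts 12 into masked quinone F3. The same acid catalysis closes it to masked target F4, in which the eclipsed norbornene fusion holds the dione ring in the half-chair that the final enedione also adopts. Retro-Diels–Alder reaction (o-dichlorobenzene, 180 °C, N2 sparge) as the last operation then releases 15.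

**Step 3.** The ee depends on the catalyst distinguishing two carbonyl groups that differ only by a remote prenyl group.

The fallback sets out from 5 and 6 and comes back at 7, using resolution with recycling instead of asymmetric catalysis. The uncatalysed cycloaddition (CH2Cl2, 0 °C) gives the racemic endo adduct, that is 7 and its antipode ent-7 F5. These are separated by preparative SFC on a chiral phase. F5 is cracked (o-dichlorobenzene, 180 °C) back to 5 and 6 and fed in again.

**Further compounds**
F1 | step 5 | (1S,6R)-3-(3-methylbut-2-en-1-yl)-7-oxabicyclo[4.1.0]hept-3-ene-2,5-dione | CC(C)=CCC1=CC(=O)[C@@H]2O[C@@H]2C1=O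
F2 | step 5 | 2,3-epoxy-2,3-dihydro derivative of 13, oxirane on the face bearing prenyl and H-8a (anti to the new ring) | CC(C)=CC[C@@]12C(=O)[C@H]3O[C@H]3C(=O)[C@@H]1CC(C)=C[C@@H]2c1cc(OC)ccc1OC
F3 | step 6 | norbornene-masked quinone (12 with the dimethoxyphenyl group oxidised to benzoquinonyl) | CC(C)=CC[C@@]12C(=O)[C@H]3[C@H]4C=C[C@H](C4)[C@H]3C(=O)[C@@H]1CC(C)=C[C@@H]2C1=CC(=O)C=CC1=O
F4 | step 6 | norbornene-masked target (15 carrying cyclopentadiene endo across C2–C3) | CC(C)=CC[C@@]12C(=O)[C@H]3[C@H]4C=C[C@H](C4)[C@H]3C(=O)[C@@]13CC(C)=C[C@@H]2c1c(O)ccc(O)c13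
F5 | step 3 | ent-7, (1R,4S,4aR,8aS)-6-prenyl-1,4,4a,8a-tetrahydro-1,4-methanonaphthalene-5,8-dione | CC(C)=CCC1=CC(=O)[C@H]2[C@H]3C=C[C@H](C3)[C@H]2C1=O
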